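**Plan**

Numbering: phenanthrene locants for the carbocycle (C1 ketone, C2 OMe, C3 N, C4 quaternary C–O, C8 OH, C9 ketone); the four-carbon bridge runs from C2' (aminal CH on O4) to C5' (CH2 on N).
The pyrrolidine (N, C2'–C5') and the oxazolidine (C3, N, C2', O4, C4) share the N–C2' bond, so their outer atoms C3–N–C5'–C4'–C3'–C2'–O4–C4 form an eight-membered 1,6-oxazocine. Cutting N–C2' leaves that ring with a C3'=C4' alkene, which metathesis of an N-allyl and an O-allyl group provides.
Earlier cuts: C3–N (allylamine for methoxide on a vinylogous ester), O4–allyl, C4–OH (para-hydroxylative dearomatisation of a phenanthren-1-ol), C9–C8a (Friedel–Crafts closure of ring B), C4a–C4b (Suzuki), C9 (one-carbon homologation of the aldehyde), C4–CH3 (Suzuki).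
Forward order: ring A is dressed, joined to ring C, ring B is closed to the phenanthrene, ring A is dearomatised, the eight-membered ring is closed, then one bond closes pyrrolidine and oxazolidine together; O9 and O8 are unmasked last.
Stereochemistry: C4 (R) comes from a chiral-iodoarene-catalysed hydroxylation; C2' (S, H-2' cis to the C4 methyl) is set from C4 under reversible N,O-acetal formation.

Key step: step 16

Remark: the 8,9-dioxygenated ring B is assumed to rest as the C9-keto/C10-methylene tautomer drawn for the target once the free 8-OH can hydrogen-bond to O9, and as the 9-naphthol while O8 is methylated; the forms differ only by prototropy and need no step.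

**Route**

Step 1
Reactants: 1 2,3,4-trimethoxybenzaldehyde
Product: 2 2-hydroxy-3,4-dimethoxybenzaldehyde
Conditions: BCl3 (1.1 equiv), CH2Cl2, 0 °C to rt; aq. HCl work-up
Reagents that add atoms: none
Why: Chelation-controlled ortho-demethylation of an aryl methyl ether: boron held on the formyl oxygen reaches only the neighbouring methoxy group, so that methyl alone should be lost.

Step 2
Reactants: 2 2-hydroxy-3,4-dimethoxybenzaldehyde
Product: 3 5-bromo-2-hydroxy-3,4-dimethoxybenzaldehyde
Conditions: NBS, MeCN, 0 °C to rt
Reagents that add atoms: N-bromosuccinimide, O=C1CCC(=O)N1Br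
Why: Electrophilic aromatic bromination should go to C5, para to the free phenol and ortho to a methoxy group, because C6 is only meta to the hydroxyl and ortho to the formyl group.

Step 3
Reactants: 3 5-bromo-2-hydroxy-3,4-dimethoxybenzaldehyde
Product: 4 2-(benzyloxy)-5-bromo-3,4-dimethoxybenzaldehyde
Conditions: BnBr, K2CO3, DMF, 50 °C
Reagents that add atoms: benzyl bromide, BrCc1ccccc1
Why: Williamson etherification of the acidic salicylaldehyde phenol; the benzyl group marks the oxygen that becomes the C1 phenol and can later be removed by hydrogenolysis beside methyl and MOM ethers.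

Step 4
Reactants: 4 2-(benzyloxy)-5-bromo-3,4-dimethoxybenzaldehyde
Product: 5 2-(benzyloxy)-3,4-dimethoxy-5-methylbenzaldehyde
Conditions: MeB(OH)2, Pd(dppf)Cl2 (5 mol%), K2CO3, 1,4-dioxane/H2O, 90 °C
Reagents that add atoms: methylboronic acid, CB(O)O
Why: Suzuki–Miyaura methylation of the aryl bromide, which tolerates the aldehyde and the ethers and installs the future C4 methyl group.

Step 5
Reactants: 5 2-(benzyloxy)-3,4-dimethoxy-5-methylbenzaldehyde
Product: 7 2-[2-(benzyloxy)-3,4-dimethoxy-5-methylphenyl]acetonitrile, via formamide adduct 6 (not isolated)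
Conditions: TosMIC, KOtBu, DME, −50 °C; then MeOH, reflux
Reagents that add atoms: tosylmethyl isocyanide, Cc1ccc(cc1)S(=O)(=O)C[N+]#[C-]
Why: van Leusen reductive cyanation: the TosMIC anion adds to the aldehyde, the oxazoline opens to the N-(1-tosylalkenyl)formamide 6, and methanolysis with loss of sulfinate leaves the nitrile with one more carbon (the future C9); it is done before ring C is attached so that no electron-rich neighbouring ring can interfere.

Step 6
Reactants: 7 2-[2-(benzyloxy)-3,4-dimethoxy-5-methylphenyl]acetonitrile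
Product: 8 2-[2-(benzyloxy)-6-bromo-3,4-dimethoxy-5-methylphenyl]acetonitrile
Conditions: NBS, MeCN, rt, dark
Reagents that add atoms: N-bromosuccinimide, O=C1CCC(=O)N1Br
Why: Electrophilic aromatic bromination at the only free ring position, para to a methoxy group, on a ring no longer deactivated by a formyl group; ionic conditions in the dark should avoid benzylic bromination.

Step 7
Reactants: 8 2-[2-(benzyloxy)-6-bromo-3,4-dimethoxy-5-methylphenyl]acetonitrile; 9 3,5-dimethoxyphenylboronic acid
Product: 10 2-[3-(benzyloxy)-3',4,5,5'-tetramethoxy-6-methylbiphenyl-2-yl]acetonitrile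
Conditions: Pd(OAc)2 (5 mol%), SPhos (10 mol%), K3PO4, toluene/H2O, 100 °C
Reagents that add atoms: 3,5-dimethoxyphenylboronic acid (compound 9), COc1cc(OC)cc(B(O)O)c1
Why: Suzuki–Miyaura coupling with a dialkylbiarylphosphine ligand, chosen because the bromide has two ortho substituents while the boronic acid has none; it forms the C4a–C4b bond.

Step 8
Reactants: 10 2-[3-(benzyloxy)-3',4,5,5'-tetramethoxy-6-methylbiphenyl-2-yl]acetonitrile
Product: 11 2-[3-(benzyloxy)-3',4,5,5'-tetramethoxy-6-methylbiphenyl-2-yl]acetic acid
Conditions: KOH, EtOH/H2O, reflux; then aq. HCl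
Reagents that add atoms: water, O; potassium hydroxide, [K+].[OH-]
Why: Alkaline nitrile hydrolysis; the primary nitrile is unhindered and benzyl and methyl aryl ethers are stable to hydroxide.

Step 9
Reactants: 11 2-[3-(benzyloxy)-3',4,5,5'-tetramethoxy-6-methylbiphenyl-2-yl]acetic acid
Product: 13 1-(benzyloxy)-2,3,6,8-tetramethoxy-4-methylphenanthren-9-ol, via acid chloride 12 (not isolated)
Conditions: (COCl)2, DMF (cat.), CH2Cl2, 0 °C to rt; then SnCl4 (1.2 equiv), CH2Cl2, −78 to −20 °C
Reagents that add atoms: none
Why: Intramolecular Friedel–Crafts acylation: the acyl chloride attacks the ring C position ortho to one methoxy group and para to the other (the two ortho positions of ring C are equivalent), which closes ring B, and the ketone enolises at once to the aromatic 9-phenanthrol.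

Step 10
Reactants: 13 1-(benzyloxy)-2,3,6,8-tetramethoxy-4-methylphenanthren-9-ol
Product: 14 1-(benzyloxy)-2,3,6,8-tetramethoxy-9-(methoxymethoxy)-4-methylphenanthrene
Conditions: NaH, MOMCl, THF, 0 °C to rt (crude 13 used at once)
Reagents that add atoms: chloromethyl methyl ether, COCCl
Why: O-alkylation of the phenanthrolate (Williamson type) masks the air-sensitive 9-phenanthrol as a MOM ether that tolerates the hydrogenolysis, oxidation, base, amine and ruthenium steps that follow.

Step 11
Reactants: 14 1-(benzyloxy)-2,3,6,8-tetramethoxy-9-(methoxymethoxy)-4-methylphenanthrene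
Product: 15 2,3,6,8-tetramethoxy-9-(methoxymethoxy)-4-methylphenanthren-1-ol
Conditions: H2 (1 atm), 10% Pd/C, EtOAc/EtOH, rt; kept under argon
Reagents that add atoms: none
Why: Hydrogenolysis of the benzyl aryl ether frees the C1 phenol while MOM and methyl ethers and the phenanthrene nucleus are inert under these mild conditions.

Step 12
Reactants: 15 2,3,6,8-tetramethoxy-9-(methoxymethoxy)-4-methylphenanthren-1-ol
Product: 16 (4R)-4-hydroxy-2,3,6,8-tetramethoxy-9-(methoxymethoxy)-4-methylphenanthren-1(4H)-one
Conditions: (R,R)-2,2'-[(2-iodo-1,3-phenylene)bis(oxy)]bis(N-mesitylpropanamide) (10 mol%), mCPBA (1.2 equiv), CH2Cl2/(CF3)2CHOH/H2O, −20 °C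
Reagents that add atoms: water, O
Why: Chiral-iodoarene-catalysed hydroxylative para-dearomatisation of a phenol: the peracid turns the catalyst into a trivalent iodine species that binds the phenol oxygen, and water attacks C4, the naphthalene α-type position whose change to sp3 also relieves the bay strain between the methyl group and H-5; the chiral iodine centre selects the face, and the catalyst antipode is to be chosen on this substrate so that the 4R quinol results.

Step 13
Reactants: 16 (4R)-4-hydroxy-2,3,6,8-tetramethoxy-9-(methoxymethoxy)-4-methylphenanthren-1(4H)-one; 17 allyl bromide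
Product: 18 (4R)-4-(allyloxy)-2,3,6,8-tetramethoxy-9-(methoxymethoxy)-4-methylphenanthren-1(4H)-one
Conditions: NaH, n-Bu4NI (cat.), DMF, 0 °C
Reagents that add atoms: allyl bromide (compound 17), C=CCBr
Why: Williamson allylation of the tertiary alkoxide; the quinol has no enolisable position, its only acceptor carbon (C3) is shielded, and the C4 stereocentre is not involved.

Step 14
Reactants: 18 (4R)-4-(allyloxy)-2,3,6,8-tetramethoxy-9-(methoxymethoxy)-4-methylphenanthren-1(4H)-one; 19 allylamine
Product: 20 (4R)-3-(allylamino)-4-(allyloxy)-2,6,8-trimethoxy-9-(methoxymethoxy)-4-methylphenanthren-1(4H)-one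
Conditions: allylamine (5 equiv), EtOH, 60 °C
Reagents that add atoms: allylamine (compound 19), C=CCN
Why: Addition–elimination on a vinylogous ester: C3 is the β-carbon of the C1 enone and carries the only conjugated leaving group, so the amine should replace the C3 methoxy group and give the vinylogous amide, while the C2 methoxy group on the α-carbon stays.

Step 15
Reactants: 20 (4R)-3-(allylamino)-4-(allyloxy)-2,6,8-trimethoxy-9-(methoxymethoxy)-4-methylphenanthren-1(4H)-one
Product: 21 (4R)-2,6,8-trimethoxy-9-(methoxymethoxy)-4-methylphenanthren-1(4H)-one bridged from N3 to O4 by (Z)-CH2–CH=CH–CH2 (the dihydro-1,6-oxazocine)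
Conditions: second-generation Grubbs catalyst RuCl2(H2IMes)(PCy3)(=CHPh) (5 mol%), 1,4-benzoquinone (10 mol%), ClCH2CH2Cl (2 mM), 70 °C
Reagents that add atoms: none
Why: Ring-closing metathesis: the two allyl groups sit on adjacent ring atoms (C3 sp2, C4 quaternary), which holds them together as in closures of benzo-fused eight-membered rings; the ring size allows only the Z alkene, the vinylogous amide NH is too weakly basic to bind ruthenium, and benzoquinone suppresses early alkene migration.

Step 16
Reactants: 21 the (4R)-dihydro-1,6-oxazocine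
Product: 23 (4R,2'S)-2,6,8-trimethoxy-9-(methoxymethoxy)-4-methylphenanthren-1(4H)-one with N3 and O4 both bonded to C2' of a pyrrolidine ring N–C5'H2–C4'H2–C3'H2–C2'H (fused oxazolidine–pyrrolidine N,O-acetal), via cyclic enol ether 22 (not isolated)
Conditions: RuHCl(CO)(PPh3)3 (5 mol%), (PhO)2P(O)OH (10 mol%), toluene, 80 °C
Reagents that add atoms: none
Why: The ruthenium hydride adds to and leaves the ring alkene reversibly and so moves it from C3'=C4' to either side; the isomer with the C2'=C3' enol ether (22) is protonated by the phosphoric acid at C3', and the vinylogous-amide NH across the ring attacks the resulting oxocarbenium carbon C2', making the N–C2' bond. The closest known reaction type is the relay of ruthenium hydride isomerisation of an allyl ether to an enol ether with Brønsted acid-catalysed N,O-acetal formation, here run in transannular form. The single new bond closes the pyrrolidine by 5-exo-trig attack (the C2'=O+ bond lies outside that ring) and the oxazolidine by 5-endo-trig attack (the C2'=O+ bond lies inside it), the usual way oxazolidines form from oxocarbenium or iminium ions. C2' is the only new stereocentre and is controlled by C4 under equilibrating conditions, since the N,O-acetal reopens in the acid: the isomer with the three pyrrolidine methylene carbons on the oxazolidine face away from the C4 methyl group (H-2' cis to methyl, 2'S) should be the more stable one. The step needs the alkene to end next to oxygen and not next to nitrogen; the enamine-type isomer (C4'=C5') has no internal nucleophile for its iminium ion and is returned by the hydride, so only the enol ether is drained, and the cis attachment of the bridge at C3 and C4 holds N within bonding distance of C2'. The weak acid in dry toluene should leave the aryl MOM ether and the tertiary C4–O bond alone.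

Step 17
Reactants: 23 the MOM-protected N,O-acetal
Product: 24 (4R,2'S)-9-hydroxy-2,6,8-trimethoxy-4-methyl N,O-acetal (23 without the MOM group)
Conditions: NaHSO4·SiO2, CH2Cl2, rt
Reagents that add atoms: none
Why: Acid-catalysed hydrolysis of the phenolic MOM acetal on silica-supported hydrogen sulfate, a mild method for aryl MOM ethers; if the N,O-acetal opens under the acid it should reclose to the same thermodynamic isomer.

Step 18
Reactants: 24 the 9-hydroxy-8-methoxy N,O-acetal
Product: 25 CNP0528850.1 (target)
Conditions: BCl3 (3 equiv), CH2Cl2, −78 to 0 °C; then MeOH, aq. NaHCO3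
Reagents that add atoms: none
Why: Chelation-controlled demethylation of an aryl methyl ether: boron held on O9 forms a six-membered chelate only with the peri O8 methoxy group, chloride removes that methyl, the O2 and O6 methyl ethers lack such a chelate, and after hydrolysis ring B should settle as the hydrogen-bonded C9 ketone of the target.

**Compound list**

1 | 2,3,4-trimethoxybenzaldehyde | COc1ccc(C=O)c(OC)c1OC | starting material
2 | 2-hydroxy-3,4-dimethoxybenzaldehyde | COc1ccc(C=O)c(O)c1OC | intermediate
3 | 5-bromo-2-hydroxy-3,4-dimethoxybenzaldehyde | COc1c(Br)cc(C=O)c(O)c1OC | intermediate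
4 | 2-(benzyloxy)-5-bromo-3,4-dimethoxybenzaldehyde | COc1c(Br)cc(C=O)c(OCc2ccccc2)c1OC | intermediate
5 | 2-(benzyloxy)-3,4-dimethoxy-5-methylbenzaldehyde | COc1c(C)cc(C=O)c(OCc2ccccc2)c1OC | intermediate
6 | N-{2-[2-(benzyloxy)-3,4-dimethoxy-5-methylphenyl]-1-tosylethenyl}formamide (potassium salt in the flask, not isolated) | O=CNC(=Cc1cc(C)c(OC)c(OC)c1OCc1ccccc1)S(=O)(=O)c1ccc(C)cc1 | intermediate
7 | 2-[2-(benzyloxy)-3,4-dimethoxy-5-methylphenyl]acetonitrile | N#CCc1cc(C)c(OC)c(OC)c1OCc1ccccc1 | intermediate
8 | 2-[2-(benzyloxy)-6-bromo-3,4-dimethoxy-5-methylphenyl]acetonitrile | N#CCc1c(Br)c(C)c(OC)c(OC)c1OCc1ccccc1 | intermediate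
9 | 3,5-dimethoxyphenylboronic acid | COc1cc(OC)cc(B(O)O)c1 | starting material
10 | 2-[3-(benzyloxy)-3',4,5,5'-tetramethoxy-6-methylbiphenyl-2-yl]acetonitrile | N#CCc1c(-c2cc(OC)cc(OC)c2)c(C)c(OC)c(OC)c1OCc1ccccc1 | intermediate
11 | 2-[3-(benzyloxy)-3',4,5,5'-tetramethoxy-6-methylbiphenyl-2-yl]acetic acid | OC(=O)Cc1c(-c2cc(OC)cc(OC)c2)c(C)c(OC)c(OC)c1OCc1ccccc1 | intermediate
12 | 2-[3-(benzyloxy)-3',4,5,5'-tetramethoxy-6-methylbiphenyl-2-yl]acetyl chloride (not isolated) | ClC(=O)Cc1c(-c2cc(OC)cc(OC)c2)c(C)c(OC)c(OC)c1OCc1ccccc1 | intermediate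
13 | 1-(benzyloxy)-2,3,6,8-tetramethoxy-4-methylphenanthren-9-ol | COc1c(OC)c(C)c2c(cc(O)c3c(OC)cc(OC)cc23)c1OCc1ccccc1 | intermediate
14 | 1-(benzyloxy)-2,3,6,8-tetramethoxy-9-(methoxymethoxy)-4-methylphenanthrene | COc1c(OC)c(C)c2c(cc(OCOC)c3c(OC)cc(OC)cc23)c1OCc1ccccc1 | intermediate
15 | 2,3,6,8-tetramethoxy-9-(methoxymethoxy)-4-methylphenanthren-1-ol | COc1c(OC)c(C)c2c(cc(OCOC)c3c(OC)cc(OC)cc23)c1O | intermediate
16 | (4R)-4-hydroxy-2,3,6,8-tetramethoxy-9-(methoxymethoxy)-4-methylphenanthren-1(4H)-one | COC1=C(OC)[C@@](O)(C)c2c(cc(OCOC)c3c(OC)cc(OC)cc23)C1=O | intermediate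
17 | allyl bromide | C=CCBr | starting material
18 | (4R)-4-(allyloxy)-2,3,6,8-tetramethoxy-9-(methoxymethoxy)-4-methylphenanthren-1(4H)-one | COC1=C(OC)[C@@](OCC=C)(C)c2c(cc(OCOC)c3c(OC)cc(OC)cc23)C1=O | intermediate
19 | allylamine | C=CCN | starting material
20 | (4R)-3-(allylamino)-4-(allyloxy)-2,6,8-trimethoxy-9-(methoxymethoxy)-4-methylphenanthren-1(4H)-one | COC1=C(NCC=C)[C@@](OCC=C)(C)c2c(cc(OCOC)c3c(OC)cc(OC)cc23)C1=O | intermediate
21 | (4R)-dihydro-1,6-oxazocine: 2,6,8-trimethoxy-9-(methoxymethoxy)-4-methylphenanthren-1(4H)-one with the eight-membered ring C3–N(H)–C5'H2–C4'H=C3'H–C2'H2–O–C4, Z alkene | COC1=C2NC/C=C\CO[C@]2(C)c2c(cc(OCOC)c3c(OC)cc(OC)cc23)C1=O | intermediate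
22 | (4R)-cyclic enol ether: isomer of 21 with the ring C3–N(H)–C5'H2–C4'H2–C3'H=C2'H–O–C4, Z (not isolated) | COC1=C2NCC/C=C\O[C@]2(C)c2c(cc(OCOC)c3c(OC)cc(OC)cc23)C1=O | intermediate
23 | (4R,2'S)-N,O-acetal: 2,6,8-trimethoxy-9-(methoxymethoxy)-4-methylphenanthren-1(4H)-one with N3 and O4 both on C2' of the pyrrolidine N–C5'H2–C4'H2–C3'H2–C2'H, H-2' cis to the C4 methyl | COC1=C2N3CCC[C@@H]3O[C@]2(C)c2c(cc(OCOC)c3c(OC)cc(OC)cc23)C1=O | intermediate
24 | (4R,2'S)-9-hydroxy-2,6,8-trimethoxy-4-methyl N,O-acetal (23 without MOM, written as the 9-naphthol) | COC1=C2N3CCC[C@@H]3O[C@]2(C)c2c(cc(O)c3c(OC)cc(OC)cc23)C1=O | intermediate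
25 | CNP0528850.1: (4R,2'S)-8-hydroxy-2,6-dimethoxy-4-methyl-4,10-dihydrophenanthrene-1,9-dione with N3 and O4 both on C2' of the fused pyrrolidine | COC1=C2N3CCC[C@@H]3O[C@]2(C)C2=C(CC(=O)c3c(O)cc(OC)cc32)C1=O | target

**Step count and weak points**

Total: 18 steps. Longest linear sequence: 18 steps (from 1; compounds 9, 17 and 19 are bought).

Step 12 (dearomatisation). Water may attack the methoxy-bearing ortho carbon C2 instead of C4, which after loss of methanol leads to an ortho-quinone. The catalyst may also differentiate the two faces poorly, or the peracid may oxidise the electron-rich nucleus without the catalyst. The fallback sets out from 15 and uses sensitised photooxygenation (O2, tetraphenylporphyrin, visible light, CH2Cl2, −40 °C). Singlet oxygen adds across C1 and C4 of the phenol ring, so the oxygen can only arrive para, and the endoperoxide opens to the racemic 4-hydroperoxy-2,3,6,8-tetramethoxy-9-(methoxymethoxy)-4-methylphenanthren-1(4H)-one F1. Dimethyl sulfide reduces it to the racemic quinol F2. The enantiomers are separated by preparative chromatography on a chiral stationary phase, and the 4R enantiomer is compound 16, where the route is rejoined.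

Step 16 (key step). The hydride catalyst may be quenched by the acid or may rest at the enamine-type alkene isomer, so the enol ether is not supplied. The N,O-acetal may also form as a mixture at C2' that equilibrates slowly. The fallback sets out from 16 and reaches the same compound by condensation chemistry. 4,4-Diethoxybutan-1-amine (EtOH, 60 °C) replaces the C3 methoxy group and gives (4R)-3-[(4,4-diethoxybutyl)amino]-4-hydroxy-2,6,8-trimethoxy-9-(methoxymethoxy)-4-methylphenanthren-1(4H)-one F3. PPTS in wet acetone then frees the aldehyde, which condenses with the NH and the C4 hydroxyl to the fused pyrrolidine–oxazolidine under the same thermodynamic control. The route is rejoined at 23.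

Step 18 (final demethylation). The Lewis acid may ionise the N,O-acetal, with loss or scrambling of C2' and decomposition, or may also remove the C2 methyl ether through a five-membered chelate with the C1 carbonyl. The fallback sets out from 21 and exposes no N,O-acetal to boron. NaHSO4·SiO2 removes the MOM group to give the 9-hydroxy-dihydro-1,6-oxazocine F4. BCl3 then removes the peri O8 methyl group to give the 8-hydroxy-9-keto dihydro-1,6-oxazocine F5. The conditions of step 16 then carry F5 through its cyclic enol ether F6 by the same transannular closure directly to the target 25.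

**Further compounds**

F1 | step 12 | rac-4-hydroperoxy-2,3,6,8-tetramethoxy-9-(methoxymethoxy)-4-methylphenanthren-1(4H)-one | COC1=C(OC)C(OO)(C)c2c(cc(OCOC)c3c(OC)cc(OC)cc23)C1=O
F2 | step 12 | rac-4-hydroxy-2,3,6,8-tetramethoxy-9-(methoxymethoxy)-4-methylphenanthren-1(4H)-one | COC1=C(OC)C(O)(C)c2c(cc(OCOC)c3c(OC)cc(OC)cc23)C1=O
F3 | step 16 | (4R)-3-[(4,4-diethoxybutyl)amino]-4-hydroxy-2,6,8-trimethoxy-9-(methoxymethoxy)-4-methylphenanthren-1(4H)-one | COC1=C(NCCCC(OCC)OCC)[C@@](O)(C)c2c(cc(OCOC)c3c(OC)cc(OC)cc23)C1=O
F4 | step 18 | (4R)-9-hydroxy-2,6,8-trimethoxy-4-methyl dihydro-1,6-oxazocine (21 without MOM) | COC1=C2NC/C=C\CO[C@]2(C)c2c(cc(O)c3c(OC)cc(OC)cc23)C1=O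
F5 | step 18 | (4R)-8-hydroxy-2,6-dimethoxy-4-methyl-9-keto dihydro-1,6-oxazocine (C10 methylene tautomer) | COC1=C2NC/C=C\CO[C@]2(C)C2=C(CC(=O)c3c(O)cc(OC)cc32)C1=O
F6 | step 18 | (4R)-cyclic enol ether isomer of F5 (ring C3–N–C5'H2–C4'H2–C3'H=C2'H–O–C4) | COC1=C2NCC/C=C\O[C@]2(C)C2=C(CC(=O)c3c(O)cc(OC)cc32)C1=O
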